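The pitfall in west, north-east and north-west is to read their charges of Q, from 25.0 mM to 56.0 mM, as a ladder of speeds and to expect most from the flask with most Q. I take it that in each flask L starts chains, the carrier Z passes through, and J ends up as E.

| setting | Thursday's | Tuesday's | west | north-east | north-west |
|---|---|---|---|---|---|
| J | 10 mM | 10 mM | 10 mM | 10 mM | 10 mM |
| Q | 15 mM | 43 mM | 56.0 mM | 25.0 mM | 38.0 mM |
| L | 0.20 mM | 0.20 mM | 0.20 mM | 0.20 mM | 0.20 mM |
| remark | run made earlier | run made earlier |  |  |  |
| time |  |  | 15 min | 15 min | 15 min |

- Thursday's (time / min: J / %, Z / %, E / %): 0.667: 95.4, 0.5, 6.1; 2.00: 88.8, 1.2, 13.8; 4.00: 78.2, 0.8, 22.0; 6.00: 67.4, 0.6, 29.2; 8.00: 59.0, 0.9, 40.8; 10.0: 53.3, 0, 47.0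
- Tuesday's (time / min: J / %, Z / %, E / %): 0.667: 95.6, 0, 3.7; 2.00: 88.2, 0, 12.4; 4.00: 78.0, 0, 22.0; 6.00: 70.4, 0, 29.7; 8.00: 61.1, 0, 39.3; 10.0: 54.0, 0, 48.1

(readings scatter by 1 percentage point)

- which of these there is most of at the end, counted by the J in it, west (J / E / Z)
- which of these there is most of at the end, counted by the J in it, north-east (J / E / Z)
- which of these there is most of at the end, counted by the J in it, north-west (J / E / Z)
- how much there is at the end of the one of these that leads, in percent of the J charged: west
- how much there is at the end of the one of these that leads, in percent of the J charged: north-east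
- how much there is at the end of the one of these that leads, in percent of the J charged: north-west

I reckon with the rate alone. Z stays at or below 1.2% on Thursday while E climbs to 47.0%, so I take Z as steady and let its making and removal balance, which leaves the rate to be read from the loss of J. Raising Q by a factor of 2.87 changes the J left at 10.0 min by 0.7 percentage points, less than the scatter of 1 point, so I give Q a slowing factor of one. The two runs together give 0.0623 /min, the share of the standing J lost per minute, a pseudo-first-order constant. The later readings give this share a factor of 1.01 against the earlier ones, so over those readings I see no slowing beyond the fall of J, within the scatter.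

The starting rate is therefore 0.623 mM/min, and held for 15 min it would consume 93.4% of the J. But in my reckoning the rate follows J down, and by the end it stands at 0.393 of its starting value, at 0.245 mM/min. The accumulated slowing leaves 60.7% of the J lost, which I count as E in each flask. The forecast names E as the leader everywhere, at 60%, 60% and 60%, holding that “the rate is essentially zero order in Q”.

West, north-east and north-west give E at 60.2%, 60.2% and 60.2%, the leader the forecast names and within its margin.

    Q + Z → E + D (k = 14000 /M/s)
    J + D → Z (k = 25800 /M/s)
    2 D → G (k = 2.60 × 10⁷ /M/s)
    E → X (k = 6.72 × 10⁻⁵ /min)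
    L → 2 D (k = 0.0136 /min)

North-east has not come to rest at 15 min: J still stands at 39.8%, and by 150 min E gains a further 39 points, reaching 98.9%. My constant, carried on, puts J at 2.38% in north-east after 60.0 min, where the flask holds 4.14% with L at 44.2% of its charge. At 150 min the constant gives 0.00874%, where north-east holds 0.229% of J with L at 13.0%, and X has reached 0.886%.

The data were computed for substances that don't exist; scatter was added.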